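All runs were generated by integration for substances that don't exist; noise was put on by code.

An equilibrium cannot stand at two heights from one charge, yet from 0.400 M of starting material the target stalls near 0.203 M in the south run, with 0.0400 M of free catalyst, and near 0.251 M in the west run, with 0.0600 M, each height being the mean of the last 3 readings; two of us disagree about what stops these flasks.

| setting | south | west | south-west |
|---|---|---|---|
| starting material | 0.400 M | 0.400 M | 0.400 M |
| free catalyst | 0.0400 M | 0.0600 M | 0.0400 M |
| time |  |  | 960 h |

| run | time / h | [target] / M |
|---|---|---|
| south run | 11 | 0.088 |
| south run | 32 | 0.156 |
| south run | 62 | 0.177 |
| south run | 98 | 0.195 |
| south run | 140 | 0.203 |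
| south run | 190 | 0.201 |
| south run | 240 | 0.206 |
| west run | 11 | 0.118 |
| west run | 32 | 0.198 |
| west run | 62 | 0.229 |
| west run | 98 | 0.242 |
| west run | 140 | 0.250 |
| west run | 190 | 0.249 |
| west run | 240 | 0.255 |

(scatter of a reading: 0.003 M)

1. how the opening rate goes with [free catalyst] round the charge of the south run: the exponent of the rate at two percent of starting material gone to target
2. target in the south-west run at 960 h, as a share of the starting material charged

- Overall: starting material -> target, with free catalyst as catalyst.
- Constant volume, constant temperature.
- Bound and free are read together.
- An order is taken over about fifteen percent of the charge, up and down.

One of us made the forecast, 0.8 for the exponent and 52% for the south-west run, on the view that “the catalyst is probably dying or being locked up”, and reads the order from the ratio of the plateaus and of the early readings.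

The other of us holds that the flask is a race for the starting material, in which a second route, indifferent to the catalyst, takes what the catalyst does not turn to target, so that the number to compare is a selectivity between the two routes. The south run gives 1.03 for the stall odds O, the target at the stall over the part of the charge that did not become target, and the west run gives 1.69. If the second route stands unchanged while the catalytic route grows with the catalyst charge, O grows as the catalytic rate does, so this side takes the logarithm of the ratio of the two O values over the logarithm of the ratio of the two charges and gets an exponent of 1.21, which is higher than the forecast's 0.8. The south-west run repeats the south recipe, so this side carries the south value of O over and expects a share of O/(1+O), or 50.8%, beside the forecast's 52%; the two sides part on the exponent.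

The simulation gives 1.2 for the exponent and 52.0% for the south-west run.

    free catalyst + starting material ⇌ catalyst-substrate complex, settled at all times (11.80 L mol⁻¹)
    catalyst-substrate complex + starting material ⇌ doubly bound catalyst, settled at all times (3.490 L mol⁻¹)
    doubly bound catalyst → target + catalyst-substrate complex (0.6696 h⁻¹)
    2 starting material → homo dimer (0.1048 L mol⁻¹ h⁻¹)
    free catalyst + impurity → spent catalyst

The run without the route of 2 starting material to homo dimer shows what holds the south-west run down: its target reaches 99.4% in place of 52.0%, so that route is the main reason for the stall, with 99% of what is missing. The forecast's view keeps its ground in the south-west run, a repeat of the south recipe, whose height it gave as 52%; there 52.0% is an O of 1.08, against the 1.03 read at the stall of the south run.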